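Remark on the chemistry: compound 14 is written as its chelated (Z)-hydroxymethylene enol, which is the same compound as the keto-aldehyde tautomer. Epoxide 13 is racemic; this is of no consequence because the target has no stereocentre.

## Analysis of the target

Licoagrodione (17) is an unsymmetrical benzil: an acyclic ethane-1,2-dione whose two carbonyl carbons carry ring A (2-hydroxy-4-methoxyphenyl) and ring B (2,4-dihydroxy-3-prenylphenyl). Apart from the two benzene rings there is no ring, and there is no stereocentre, so the task is one of connectivity and chemoselectivity only. The prenyl group sits on C3 of ring B between two phenols; strong acid would cyclise it to a chroman and electrophilic oxidants would attack its alkene. Two of the three phenols are chelated to the carbonyl groups, and the 1,2-dione is open to benzilic acid rearrangement under strong hydroxide and to ring–chain tautomerism with the ortho phenols. The difficulty is to attach two different electron-rich aryl groups to a C2 dicarbonyl unit without symmetrical products, and to place the prenyl group on the most hindered carbon of ring B. The feature the strategy rests on is the C(=O)–C(=O) bond itself. The carbonyl carbon on C1 of ring A and the carbonyl carbon on C1 of ring B form a 1,2-diaryl C2 unit, which is what is left of an isoflavonoid skeleton after loss of one carbon. The dione bond can therefore be traced to a 1,3-diaryl C3 chalcone by a 1,2-shift and a one-carbon excision.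

## Retrosynthetic reasoning

**17 to 16.** The last operation is kept trivial: the three phenols of 17 are masked as methoxymethyl ethers in 16, so only acetal C–O bonds are cut at the end. Acetals are preferred to benzyl or methyl ethers because the prenyl alkene rules out hydrogenolysis and the aryl methyl ether of ring A rules out ether-cleaving Lewis acids. The forward step must free three phenols under acid mild enough that the prenyl group does not close onto its neighbours.

**16 to 14 (through 15).** The dione C–C bond is not cut directly. The carbonyl carbon next to ring B is regarded as a former methine that carried one extra carbon as a formyl group, which leads back to 14. In the forward sense the enol of 14 is oxygenated at that carbon to hydroperoxide 15, which sheds the formyl carbon and leaves the ketone. This exchanges an unsymmetrical 1,2-diketone, hard to make selectively by acylation, for a 2-aryl-1,3-dicarbonyl compound of the kind a chalcone epoxide rearrangement delivers. The forward reaction must cleave on the formyl side only and leave the alkene and acetals alone.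

**14 to 13 (key disconnection).** In 14 the bond between the ring A carbonyl carbon and the carbon bearing ring B is cut, the aroyl group is returned to the neighbouring carbon (the formyl carbon of 14), and an oxygen bridge is restored between the two carbons. This gives epoxy ketone 13. It is the only disconnection that changes the skeleton, from 1,2-diaryl back to 1,3-diaryl. It is placed here because it turns the hardest bond of the target into one that forms by migration to a cation stabilised by ring B. The forward step must ionise the epoxide only at the ring B carbon and move aroyl, not hydride.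

**13 to 12.** Cutting both oxirane C–O bonds gives E-enone 12. The forward epoxidation must attack the electron-poor enone alkene and not the electron-rich prenyl alkene, which calls for a nucleophilic oxidant. Only the trans relative configuration is set, and it is erased in the next step.

**12 to 2 and 10 (through 11).** The enone C=C bond is the convergent cut. It divides 12 into ring A methyl ketone 2 and ring B aldehyde 10, joined forward by aldol addition to 11 and dehydration. Only 2 can enolise and 10 is a non-enolisable aldehyde, so there is no cross-selectivity problem. The ring A oxygen ortho to the ketone must be protected from here on. A free phenol would close a flavanone at this stage, a flavonol-type ring during epoxidation, and an isoflavone ring onto the formyl group after the rearrangement.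

**10 to 7, then 7 to 4 and 5, then 4 to 3.** In 10 the formyl–aryl bond is cut to give arene 7 (forward: ring lithiation to 8, formylation through adduct 9). The prenyl–aryl bond of 7 is then cut to give 4 and prenyl bromide 5 (forward through aryllithium 6). The prenyl group is introduced first because the position between the two acetal oxygens is the preferred lithiation site and is exactly the position that electrophilic prenylation of a resorcinol serves poorly. Once it is occupied, the second lithiation can only go to the equivalent C4/C6 positions. Compound 4 is the bis-acetal of resorcinol 3.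

**2 to 1.** Ketone 2 is the acetal of paeonol 1, which already holds ring A with the acetyl carbon para to the methoxy group and ortho to the hydroxy group, so no regiochemistry has to be established on ring A.

## Alternatives that were turned down

**Alternative 1: ring B built around the prenyl-bearing carbon.**
- Disconnection: ring B is cut at C1–C2 and C5–C6. It is assembled from the bis(silyl enol ether) A1 (1-methoxy-2-prenyl-1,3-bis(trimethylsilyloxy)buta-1,3-diene) and the terminal ynone A2, which carries ring A and the two future dione carbons at the benzoin oxidation level.
- Forward key step: the terminal carbon of A1 adds to the alkyne terminus of A2, the resulting α-carbon closes onto the ester carbon, and loss of methanol and the silyl groups aromatises the ring to the O-silyl benzoin A3. Desilylation, benzoin oxidation and acetal removal follow.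
- For: the prenyl position is fixed by construction, no directed lithiation is needed, and ring B arrives with free phenols.
- Against: such dienes normally react as 1,3-dinucleophiles through C4 and C2 and keep the ester as a ring substituent. The required mode, in which the ester carbon becomes ring atom C2, must compete with that, and the prenyl-substituted diene is hindered. A2 needs its own multi-step synthesis. A free prenyl-resorcinol under Lewis acid invites chroman formation. Three more steps follow the key step.
- Comparison: the regiochemical certainty is matched in the chosen route by lithiation between two acetal oxygens, and the chosen route is shorter with each bond formed by a well-tried reaction.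

**Alternative 2: coumaranone arylation.**
- Disconnection: the bond between the ring B carbonyl carbon and C1 of ring B is cut. Ring A and both dione carbons are taken from 6-methoxybenzofuran-3(2H)-one A4, and ring B from the aryl bromide A5.
- Forward key step: palladium-catalysed arylation of the enolate of A4 with A5 gives A6. Hydroxylation of A6 at C2 gives the cyclic hemiketal, the ring-closed tautomer of the benzil, and acid then opens it and removes the acetals.
- For: it is short and convergent, and the furanone ring protects the ring A phenol and holds both dione carbons.
- Against: the enolate of A4 is prone to self-condensation. Oxidative addition of the electron-rich, ortho-substituted bromide A5 to zerovalent palladium is slow. The product A6 is more acidic than A4, so a second arylation and premature air oxidation compete.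
- Comparison: on step count this alternative is somewhat stronger than the chosen route. The chosen route offers carbon–carbon bond formation by a simple aldol condensation with no competing enolate pathways, and a rearrangement whose regiochemistry is dictated by the substrate.

**Alternative 3: oxalyl linchpin.**
- Disconnection: both aryl–carbonyl bonds are cut, and the C2 unit is supplied by 1,4-dimethylpiperazine-2,3-dione A7.
- Forward key step: the ring A aryllithium A8 and then the ring B aryllithium (compound 8 of the chosen route) add in sequence to the two amide carbonyls of A7. This gives the tris(methoxymethyl) ether A9, which is identical with 16.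
- For: it is the most convergent plan and reaches 16 in about five steps, clearly fewer than the chosen route.
- Against: the first addition must stop cleanly at the mono-adduct and the second must be a different, ortho-substituted and chelated aryllithium. Incomplete or double addition of one partner gives symmetrical benzils or keto amides that are hard to separate from A9. A8 cannot be made by directed deprotonation, because ring A would be lithiated between its two oxygen substituents, so a brominated precursor and halogen–lithium exchange are needed.
- Comparison: the chosen route is longer. In return the unsymmetrical connectivity is guaranteed by construction, since each aryl group enters through a different functional group, and ring A comes from cheap 1 with its carbonyl carbon already in place.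

Key step: step 7

## Route

Step 1
Reactants: 1 paeonol (1-(2-hydroxy-4-methoxyphenyl)ethan-1-one)
Product: 2 1-[4-methoxy-2-(methoxymethoxy)phenyl]ethan-1-one
Conditions: MOMCl, K2CO3, acetone, reflux
Reagents that add atoms: chloromethyl methyl ether, COCCl
Why: O-alkylation of the phenoxide (MOM ether formation); carbonate in refluxing acetone overcomes the hydrogen bond of the chelated phenol to the ketone. The acetal withstands all later basic, organometallic and oxidative steps and blocks the ring closures a free ortho phenol would undergo.

Step 2
Reactants: 3 resorcinol
Product: 4 1,3-bis(methoxymethoxy)benzene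
Conditions: MOMCl (2.5 equiv), K2CO3, acetone, 0 °C to rt
Reagents that add atoms: chloromethyl methyl ether, COCCl
Why: Double MOM ether formation by O-alkylation; the two acetal groups then serve as directing groups for both lithiations and as the final phenol protection.

Step 3
Reactants: 4 1,3-bis(methoxymethoxy)benzene; 5 prenyl bromide (1-bromo-3-methylbut-2-ene)
Product: 7 1,3-bis(methoxymethoxy)-2-(3-methylbut-2-en-1-yl)benzene, via 2,6-bis(methoxymethoxy)phenyllithium 6 (not isolated)
Conditions: n-BuLi, THF, 0 °C to rt; CuI (10 mol %), then 5, −40 °C to rt
Reagents that add atoms: none
Why: Directed ortho-metalation: the C2–H between the two MOM ethers is the most acidic ring position and is held by both acetal oxygens, so 6 forms regioselectively. Copper-catalysed allylic substitution at the primary carbon of 5 then gives the linear prenyl arene.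

Step 4
Reactants: 7 1,3-bis(methoxymethoxy)-2-(3-methylbut-2-en-1-yl)benzene
Product: 10 2,4-bis(methoxymethoxy)-3-(3-methylbut-2-en-1-yl)benzaldehyde, via 2,4-bis(methoxymethoxy)-3-prenylphenyllithium 8 (not isolated), via lithium hemiaminal alkoxide 9 (not isolated)
Conditions: n-BuLi, TMEDA, THF, −20 to 0 °C; DMF, 0 °C to rt; H2O
Reagents that add atoms: N,N-dimethylformamide, CN(C)C=O
Why: Second directed ortho-metalation: with C2 blocked, a MOM oxygen delivers the n-BuLi–TMEDA complex to C4 (C6 is equivalent by symmetry), which should be faster than lateral deprotonation of the prenyl CH2. Formylation of 8 with DMF stops at the tetrahedral adduct 9, which releases the aldehyde only on aqueous work-up, so no over-addition occurs.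

Step 5
Reactants: 2 1-[4-methoxy-2-(methoxymethoxy)phenyl]ethan-1-one; 10 2,4-bis(methoxymethoxy)-3-(3-methylbut-2-en-1-yl)benzaldehyde
Product: 12 (E)-3-[2,4-bis(methoxymethoxy)-3-(3-methylbut-2-en-1-yl)phenyl]-1-[4-methoxy-2-(methoxymethoxy)phenyl]prop-2-en-1-one, via aldol beta-hydroxy ketone 11 (not isolated)
Conditions: KOH, EtOH–H2O, rt
Reagents that add atoms: none
Why: Claisen–Schmidt condensation: 2 is the only enolisable partner and 10 the only aldehyde, and E1cB dehydration of 11 gives the conjugated E-enone as the thermodynamic product. The acetals and the prenyl group are inert to aqueous alkali.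

Step 6
Reactants: 12 (E)-3-[2,4-bis(methoxymethoxy)-3-(3-methylbut-2-en-1-yl)phenyl]-1-[4-methoxy-2-(methoxymethoxy)phenyl]prop-2-en-1-one
Product: 13 rac-[(2S,3R)-3-{2,4-bis(methoxymethoxy)-3-(3-methylbut-2-en-1-yl)phenyl}oxiran-2-yl][4-methoxy-2-(methoxymethoxy)phenyl]methanone (trans epoxide; racemic; one enantiomer drawn)
Conditions: 30% aq. H2O2, NaOH, MeOH–THF, 0 °C to rt
Reagents that add atoms: hydrogen peroxide, OO
Why: Weitz–Scheffer nucleophilic epoxidation: hydroperoxide anion adds to the enone β-carbon and the enolate closes with loss of hydroxide. Bond rotation in the enolate gives the trans epoxide as a racemate, and the nucleophilic oxidant does not react with the electron-rich prenyl alkene.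

Step 7
Reactants: 13 rac-[(2S,3R)-3-{2,4-bis(methoxymethoxy)-3-(3-methylbut-2-en-1-yl)phenyl}oxiran-2-yl][4-methoxy-2-(methoxymethoxy)phenyl]methanone
Product: 14 (Z)-2-[2,4-bis(methoxymethoxy)-3-(3-methylbut-2-en-1-yl)phenyl]-3-hydroxy-1-[4-methoxy-2-(methoxymethoxy)phenyl]prop-2-en-1-one (enol form of the alpha-formyl deoxybenzoin)
Conditions: BF3·OEt2 (0.5 equiv), CH2Cl2, −78 to −20 °C, 15 min; aq. NaHCO3
Reagents that add atoms: none
Why: BF3 coordinates the epoxide oxygen and the C–O bond at C3, the carbon bearing ring B, ionises, because the developing benzylic cation is stabilised by the ortho and para alkoxy oxygens of ring B whereas C2 is deactivated by the adjacent carbonyl group. The ring A aroyl group on C2 then shifts to C3 while the C2–O bond becomes the aldehyde carbonyl, which forms the bond between the two future dione carbons. The closest known reaction type is the Lewis-acid (Meinwald-type) rearrangement of trans chalcone epoxides to alpha-formyl deoxybenzoins with 1,2-acyl migration, the epoxide route to isoflavones. No ring closes and no stereocentre is created: both epoxide stereocentres are consumed and the new methine enolises to the chelated Z-hydroxymethylene ketone, so racemic 13 suffices. The step needs aroyl migration to beat hydride shift, which would give a 1,3-diaryl-propane-1,2-dione with unchanged skeleton; acyl migration is the normal course for chalcone epoxides because the carbonyl π-system can bridge to the cationic centre, and the strongly donating ring B makes ionisation at C3 easy. It also needs the MOM acetals and the prenyl alkene to survive, which substoichiometric BF3·OEt2, low temperature and a prompt bicarbonate quench should secure. The protected ring A oxygen keeps the formyl carbon from being trapped in an isoflavone ring, so it remains excisable.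

Step 8
Reactants: 14 (Z)-2-[2,4-bis(methoxymethoxy)-3-(3-methylbut-2-en-1-yl)phenyl]-3-hydroxy-1-[4-methoxy-2-(methoxymethoxy)phenyl]prop-2-en-1-one
Product: 16 1-[2,4-bis(methoxymethoxy)-3-(3-methylbut-2-en-1-yl)phenyl]-2-[4-methoxy-2-(methoxymethoxy)phenyl]ethane-1,2-dione, via alpha-hydroperoxy ketoaldehyde 15 (not isolated)
Conditions: CuBr (10 mol %), K2CO3, O2 (1 atm), DMF, rt
Reagents that add atoms: dioxygen, O=O
Why: Copper-catalysed aerobic oxidative deformylation of an alpha-aryl aldehyde: divalent copper formed under O2 oxidises the enolate of 14 to a doubly stabilised radical, which takes up O2 to give 15. The hydroperoxide closes onto the formyl carbonyl, which is more electrophilic and less hindered than the electron-rich aryl ketone, and the dioxetane fragments to the ketone and formate. The oxidant engages only the enolate, so the prenyl alkene and the acetals should be untouched.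

Step 9
Reactants: 16 1-[2,4-bis(methoxymethoxy)-3-(3-methylbut-2-en-1-yl)phenyl]-2-[4-methoxy-2-(methoxymethoxy)phenyl]ethane-1,2-dione
Product: 17 licoagrodione (1-[2,4-dihydroxy-3-(3-methylbut-2-en-1-yl)phenyl]-2-(2-hydroxy-4-methoxyphenyl)ethane-1,2-dione)
Conditions: 3 M aq. HCl, MeOH, rt to 40 °C
Reagents that add atoms: none
Why: Acid-catalysed acetal exchange of the three MOM ethers with methanol; the two ethers ortho to carbonyl groups are activated by chelation of the emerging phenols. Dilute acid near room temperature is chosen so that the prenyl alkene is not protonated and does not cyclise to a chroman.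

## Compound list

1 | paeonol (1-(2-hydroxy-4-methoxyphenyl)ethan-1-one) | CC(=O)c1ccc(OC)cc1O | starting material
2 | 1-[4-methoxy-2-(methoxymethoxy)phenyl]ethan-1-one | CC(=O)c1ccc(OC)cc1OCOC | intermediate
3 | resorcinol | Oc1cccc(O)c1 | starting material
4 | 1,3-bis(methoxymethoxy)benzene | COCOc1cccc(OCOC)c1 | intermediate
5 | prenyl bromide (1-bromo-3-methylbut-2-ene) | CC(C)=CCBr | starting material
6 | 2,6-bis(methoxymethoxy)phenyllithium | [Li]c1c(OCOC)cccc1OCOC | intermediate
7 | 1,3-bis(methoxymethoxy)-2-(3-methylbut-2-en-1-yl)benzene | COCOc1cccc(OCOC)c1CC=C(C)C | intermediate
8 | 2,4-bis(methoxymethoxy)-3-(3-methylbut-2-en-1-yl)phenyllithium | [Li]c1ccc(OCOC)c(CC=C(C)C)c1OCOC | intermediate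
9 | lithium [2,4-bis(methoxymethoxy)-3-(3-methylbut-2-en-1-yl)phenyl](dimethylamino)methanolate (racemic) | [Li]OC(N(C)C)c1ccc(OCOC)c(CC=C(C)C)c1OCOC | intermediate
10 | 2,4-bis(methoxymethoxy)-3-(3-methylbut-2-en-1-yl)benzaldehyde | O=Cc1ccc(OCOC)c(CC=C(C)C)c1OCOC | intermediate
11 | 3-[2,4-bis(methoxymethoxy)-3-(3-methylbut-2-en-1-yl)phenyl]-3-hydroxy-1-[4-methoxy-2-(methoxymethoxy)phenyl]propan-1-one (racemic) | COCOc1cc(OC)ccc1C(=O)CC(O)c1ccc(OCOC)c(CC=C(C)C)c1OCOC | intermediate
12 | (E)-3-[2,4-bis(methoxymethoxy)-3-(3-methylbut-2-en-1-yl)phenyl]-1-[4-methoxy-2-(methoxymethoxy)phenyl]prop-2-en-1-one | COCOc1cc(OC)ccc1C(=O)/C=C/c1ccc(OCOC)c(CC=C(C)C)c1OCOC | intermediate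
13 | rac-[(2S,3R)-3-{2,4-bis(methoxymethoxy)-3-(3-methylbut-2-en-1-yl)phenyl}oxiran-2-yl][4-methoxy-2-(methoxymethoxy)phenyl]methanone (trans; one enantiomer drawn) | COCOc1cc(OC)ccc1C(=O)[C@H]1O[C@@H]1c1ccc(OCOC)c(CC=C(C)C)c1OCOC | intermediate
14 | (Z)-2-[2,4-bis(methoxymethoxy)-3-(3-methylbut-2-en-1-yl)phenyl]-3-hydroxy-1-[4-methoxy-2-(methoxymethoxy)phenyl]prop-2-en-1-one | O/C=C(\C(=O)c1ccc(OC)cc1OCOC)c1ccc(OCOC)c(CC=C(C)C)c1OCOC | intermediate
15 | 2-[2,4-bis(methoxymethoxy)-3-(3-methylbut-2-en-1-yl)phenyl]-2-hydroperoxy-3-[4-methoxy-2-(methoxymethoxy)phenyl]-3-oxopropanal (racemic) | COCOc1cc(OC)ccc1C(=O)C(OO)(C=O)c1ccc(OCOC)c(CC=C(C)C)c1OCOC | intermediate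
16 | 1-[2,4-bis(methoxymethoxy)-3-(3-methylbut-2-en-1-yl)phenyl]-2-[4-methoxy-2-(methoxymethoxy)phenyl]ethane-1,2-dione | COCOc1cc(OC)ccc1C(=O)C(=O)c1ccc(OCOC)c(CC=C(C)C)c1OCOC | intermediate
17 | licoagrodione | COc1ccc(C(=O)C(=O)c2ccc(O)c(CC=C(C)C)c2O)c(O)c1 | target

## Step count and least certain steps

Total step count: 9. Longest linear sequence: 8 steps (from 3 through steps 2 to 9). The ring A branch from 1 is 6 steps.

**Step 7 (key step).** The most likely failure is Lewis-acid attack on the acetals before or alongside the rearrangement. Loss of the ring A MOM group would be followed by ring closure of the freed phenol onto the formyl carbon. Capture of the benzylic cation by the ortho acetal oxygen of ring B is a second possibility, and hydride shift in place of aroyl shift a third. The fallback gives up the rearrangement and builds the dione from the C2 unit already present in 2. It sets out from 2 and from 7 (through aryllithium 8, made as in step 4) and returns at 16. Riley oxidation of 2 with SeO2 in wet dioxane should give the arylglyoxal 2-[4-methoxy-2-(methoxymethoxy)phenyl]-2-oxoacetaldehyde F1, which is dried by azeotropic removal of water. Aryllithium 8 should add at −78 °C to the aldehyde carbonyl of F1, far more reactive than the hindered aryl ketone, to give the benzoin 2-[2,4-bis(methoxymethoxy)-3-(3-methylbut-2-en-1-yl)phenyl]-2-hydroxy-1-[4-methoxy-2-(methoxymethoxy)phenyl]ethan-1-one F2. Dess–Martin periodinane buffered with NaHCO3 then oxidises F2 to 16.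

**Step 8.** The most likely failure is loss of the formyl group by retro-Claisen cleavage before oxygenation, if traces of water are present, so that no oxygen is introduced. Fragmentation of the hydroperoxide on the aroyl side and slow autoxidation at the allylic positions are further possibilities. The fallback makes the deformylation deliberate and oxidises afterwards. It sets out from 14 and returns at 16. Aqueous Na2CO3 in MeOH should cleave 14 to the deoxybenzoin 2-[2,4-bis(methoxymethoxy)-3-(3-methylbut-2-en-1-yl)phenyl]-1-[4-methoxy-2-(methoxymethoxy)phenyl]ethan-1-one F3. Its doubly activated methylene is then oxidised to the dione 16 with air and DABCO in DMF at 90 °C, a base-mediated aerobic oxidation that, unlike SeO2, leaves the prenyl group alone.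

**Step 4.** The most likely failure is lateral deprotonation at the benzylic and allylic CH2 of the prenyl group in competition with ring lithiation, which would lead to side-chain formylation or alkene migration. The fallback replaces the organolithium formylation by a phenol-directed one. It sets out from 7 and returns at 10. Dilute HCl in MeOH at rt removes both acetals to give 2-(3-methylbut-2-en-1-yl)benzene-1,3-diol F4. Ortho-formylation with MgCl2, Et3N and paraformaldehyde in MeCN (Casnati–Skattebøl conditions) can only go to the equivalent C4/C6 positions and should give 2,4-dihydroxy-3-(3-methylbut-2-en-1-yl)benzaldehyde F5. Re-protection with excess MOMCl and K2CO3 in refluxing acetone gives 10.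

**Step 6.** The most likely failure is slow conjugate addition of hydroperoxide to an enone whose β-carbon is deactivated by the 2,4-dialkoxyaryl group, so that retro-aldol cleavage takes over on prolonged exposure to base. The fallback forms the epoxide by a Darzens condensation and bypasses 12. It sets out from 2 and 10 and returns at 13. Ketone 2 is converted with LiN(SiMe3)2 and TMSCl in THF at −78 °C into the silyl enol ether {1-[4-methoxy-2-(methoxymethoxy)phenyl]ethenyloxy}trimethylsilane F6. NBS in THF at 0 °C brominates F6 without free acid to 2-bromo-1-[4-methoxy-2-(methoxymethoxy)phenyl]ethan-1-one F7. Condensation of F7 with 10 under KOt-Bu in THF at 0 °C should give trans epoxy ketone 13 directly.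

## Further compounds

F1 | step 7 | 2-[4-methoxy-2-(methoxymethoxy)phenyl]-2-oxoacetaldehyde | O=CC(=O)c1ccc(OC)cc1OCOC
F2 | step 7 | 2-[2,4-bis(methoxymethoxy)-3-(3-methylbut-2-en-1-yl)phenyl]-2-hydroxy-1-[4-methoxy-2-(methoxymethoxy)phenyl]ethan-1-one (racemic) | COCOc1cc(OC)ccc1C(=O)C(O)c1ccc(OCOC)c(CC=C(C)C)c1OCOC
F3 | step 8 | 2-[2,4-bis(methoxymethoxy)-3-(3-methylbut-2-en-1-yl)phenyl]-1-[4-methoxy-2-(methoxymethoxy)phenyl]ethan-1-one | COCOc1cc(OC)ccc1C(=O)Cc1ccc(OCOC)c(CC=C(C)C)c1OCOC
F4 | step 4 | 2-(3-methylbut-2-en-1-yl)benzene-1,3-diol | CC(C)=CCc1c(O)cccc1O
F5 | step 4 | 2,4-dihydroxy-3-(3-methylbut-2-en-1-yl)benzaldehyde | O=Cc1ccc(O)c(CC=C(C)C)c1O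
F6 | step 6 | {1-[4-methoxy-2-(methoxymethoxy)phenyl]ethenyloxy}trimethylsilane | C=C(O[Si](C)(C)C)c1ccc(OC)cc1OCOC
F7 | step 6 | 2-bromo-1-[4-methoxy-2-(methoxymethoxy)phenyl]ethan-1-one | BrCC(=O)c1ccc(OC)cc1OCOC
A1 | alternative 1 | 1-methoxy-2-(3-methylbut-2-en-1-yl)-1,3-bis(trimethylsilyloxy)buta-1,3-diene | COC(O[Si](C)(C)C)=C(CC=C(C)C)C(=C)O[Si](C)(C)C
A2 | alternative 1 | 1-(tert-butyldimethylsilyloxy)-1-[4-methoxy-2-(methoxymethoxy)phenyl]but-3-yn-2-one (racemic) | C#CC(=O)C(O[Si](C)(C)C(C)(C)C)c1ccc(OC)cc1OCOC
A3 | alternative 1 | 2-(tert-butyldimethylsilyloxy)-1-[2,4-dihydroxy-3-(3-methylbut-2-en-1-yl)phenyl]-2-[4-methoxy-2-(methoxymethoxy)phenyl]ethan-1-one (racemic; one enantiomer drawn) | COCOc1cc(OC)ccc1[C@H](O[Si](C)(C)C(C)(C)C)C(=O)c1ccc(O)c(CC=C(C)C)c1O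
A4 | alternative 2 | 6-methoxybenzofuran-3(2H)-one | COc1ccc2c(c1)OCC2=O
A5 | alternative 2 | 1-bromo-2,4-bis(methoxymethoxy)-3-(3-methylbut-2-en-1-yl)benzene | Brc1ccc(OCOC)c(CC=C(C)C)c1OCOC
A6 | alternative 2 | 2-[2,4-bis(methoxymethoxy)-3-(3-methylbut-2-en-1-yl)phenyl]-6-methoxybenzofuran-3(2H)-one (racemic and labile at C2; one enantiomer drawn) | COc1ccc2c(c1)O[C@H](c1ccc(OCOC)c(CC=C(C)C)c1OCOC)C2=O
A7 | alternative 3 | 1,4-dimethylpiperazine-2,3-dione | CN1CCN(C)C(=O)C1=O
A8 | alternative 3 | [4-methoxy-2-(methoxymethoxy)phenyl]lithium | [Li]c1ccc(OC)cc1OCOC
A9 | alternative 3 | tris(methoxymethyl) ether of licoagrodione (identical with 16) | COCOc1cc(OC)ccc1C(=O)C(=O)c1ccc(OCOC)c(CC=C(C)C)c1OCOC
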